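## Structural features

The target is a 2-arylbenzofuran. Benzo ring A (C3a, C4–C7, C7a) is fused to furan ring B (O1, C2, C3), and C2 is bonded to C5 of a 2,2-dimethylchroman (benzene ring C fused to dihydropyran ring D). Ring A has free hydroxyls at C4 and C6 and a 2-methylbut-3-en-2-yl (reverse prenyl) group at C7, whose quaternary carbon sits between the C6 hydroxyl and O1. Ring C has one hydroxyl at C7, meta to the biaryl bond and to the ring D oxygen. There is no stereocentre, so the problems are regiochemical and chemoselective only.

The fragile groups are:
- the terminal vinyl group, which rules out hydrogenolysis once it is present and which can add the neighbouring C6 hydroxyl under protic acid;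
- the tert-allyl–aryl bond, which ipso protonation of this electron-rich ring could break;
- the nucleophilic C3 and C5 of the benzofuran, the air-sensitive polyphenol, and the tertiary alkyl aryl ether of ring D.

The real difficulty lies in placing a quaternary carbon on crowded C7, in building ring C with its unsymmetrical 1,2,3,5 pattern, and in freeing three phenols at the end without touching the alkene. The key step uses the fact that, in a ring A aryl ether, the future C3a is the only hydrogen-bearing carbon ortho to O1, because C7 is blocked by the quaternary group. That carbon is activated by O1 and the C4 oxygen (both ortho) and by the C6 oxygen (para), so a C3–C3a closure from a chain on O1 has one possible site.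

## Logic of the disconnections

19 to 18. The three aryl O–CH2Ph bonds (C4–O and C6–O of ring A, C7–O of ring C) are cut. Benzyl ethers survive heat, base, hydride and mild Lewis acid and keep ring A electron-rich for the ring closure. The demand is that cleavage cannot be hydrogenolytic, so it must be a low-temperature Lewis-acid dealkylation with a cation trap.

18 to 16 (through 17). The C3–C3a bond of ring B is cut and C3 returns to the aldehyde oxidation level. The cut is made here because C3a is the only free ortho carbon and is triply activated. The 2-arylbenzofuran becomes an acyclic aryl alkyl ether, one ring fewer, with two aromatic halves that can be made separately. The demands are an electrophile mild enough for the vinyl group, the benzyl ethers and ring D, and a carbonyl that is an aldehyde on the carbon next to the aryl-bearing carbon, so that the aryl ends at C2.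

16 to 15. No skeletal bond is cut; the aldehyde is traced to a methyl ester. The ester is robust and activates its α-carbon for substitution, whereas the aldehyde is too labile to carry. The demand is a reduction that stops at the aldehyde, with the crude product used at once.

15 to 5 + 14. The ether bond between the phenolic oxygen (future O1) and the α-carbon (future C2) is cut. This is the most convergent cut and gives two halves of similar size. The demand is O-alkylation, not C-alkylation, of a hindered, electron-rich phenoxide by a secondary benzylic bromide.

5 to 3 (through 4) to 1 + 2. The aryl–C(quaternary) bond at the future C7 is traced by a retro-[3,3] shift to an allyl aryl ether, and the O–allyl bond is then cut. A sigmatropic shift delivers the tertiary terminus only to an ortho carbon. Both ortho carbons of 1 are equivalent, so there is no regiochemical choice. The demand is that the rearrangement stops at the ortho phenol, without para migration and without closure onto the new vinyl group.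

14 to 13. The C–Br bond α to the ester is cut. The demand is ionic (enolate) halogenation, because a radical or electrophilic brominating agent would attack ring C and the benzylic C4 of ring D.

13 to 12 to 11 to 10. The benzyl ether at C7 is cut, then the tertiary O1–C2 bond of ring D, then the side chain is desaturated and both phenols are re-masked. In 11 only one phenol is ortho to the hydroxyalkyl chain, so ring D can close in one direction only and the two oxygens are told apart by geometry. The demand is that this hydrogenation takes place before any alkene that must survive is in the molecule, which holds because the ring A half is joined later.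

10 to 8 + 9. The aryl–alkynyl bond (future C4a–C4) is cut. One inexpensive piece then brings C4, C3, C2, both methyls and the ring oxygen's partner carbon. The demand is a coupling at a carbon flanked by two ortho substituents, hence an iodide.

8 to 7 to 6. The C–I bond at the future C4a and the two benzyl ether bonds are cut. The carbon ortho to the acetate chain and para to an ether is the most reactive site, and the two such carbons of 7 are identical. The demand is mono-iodination away from the carbon between the two ethers.

## Other disconnections considered

Alternative 1: Ring C is cut at chroman bonds C5–C6 and C8–C8a. In the forward step an alkoxide base adds tert-butyl acetoacetate A2 through its central carbon to the exocyclic carbon of the arylidene lactone A1; the acetyl methyl then acylates on the lactone carbonyl, giving the cyclohexane-1,3-dione A3 with the ring D carbons as a hydroxyalkyl chain.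
- In favour: every substituent of ring C is placed by connectivity, which is better than the chosen plan, where ring C depends on the site selectivity of an iodination. The anionic conditions are also kinder to the vinyl group than a Lewis acid.
- Against: A3 is two oxidation levels below a resorcinol. Ester cleavage, decarboxylation, dehydrogenation and closure of ring D must follow, and the oxidant has to spare an electron-rich benzofuran and a terminal alkene. The Michael acceptor is a trisubstituted alkene deactivated by the donor heteroaryl group. The three stereocentres that are set are all erased later.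
- Comparison: the benzofuran must still be made first, so ring B is not avoided and the step count is higher. Mechanistically it is sound, but its weak point is a late oxidation, whereas the chosen plan needs no redox change after the union.

Alternative 2: Rings C and D are cut together at C4a–C8a, C5–C6 and C7–C8. In the forward step Cp*RuCl(cod) A6 cyclotrimerises the ynol-ether diyne A4 with the alkynyl boronate A5 at room temperature to give the aryl boronate A7, whose C–B bond would later be oxidised to the C7 hydroxyl.
- In favour: three bonds and two rings form in one neutral step. On bonds made per step this is better than the chosen plan, and the meta placement of boron relative to the benzofuranyl group is the sterically expected one.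
- Against: A4 is a tertiary-alkyl ynol ether, a class that loses an alkene by retro-ene reaction to a ketene on gentle warming, and it is not simple to prepare. The regiochemistry rests on the catalyst and not on the substrate. The vinyl group could bind the metal. The acetal protecting groups need protic acid at the end, which is no safer for the reverse prenyl phenol than the Lewis acid of the chosen plan.
- Comparison: it would be shorter if A4 could be handled, but it carries more untested selectivity. The chosen closure has no regiochemical choice at all.

Alternative 3: Ring C is cut at C4a–C5. In the forward step aqueous hydroxide folds the triketone A8 by aldol addition of its chain-side methylene to the benzofuranyl ketone, and dehydration gives the prenyl resorcinol A9; acid would later close ring D.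
- In favour: only one six-membered aldol is possible, so ring C's pattern is fixed by the chain. This is equal to or better than the iodination of the chosen plan. Base leaves the vinyl group alone, and ring C needs no protecting group.
- Against: the attacking methylene is the least acidic one and the ketone is deactivated by the benzofuran. Triketones can also close through oxygen to pyranones or cleave by retro-Claisen reaction under hydroxide. The later acid closure of ring D must discriminate between two alkenes.
- Comparison: ring C might be reached in fewer steps, but the benzofuran with the C7 quaternary group must again be built beforehand. The chosen plan makes both halves independently and joins them late.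

Key step: step 11

Remarks on the chemistry: the carbon that becomes C2 is a stereocentre in 14–17; it is carried as a racemate and erased when ring B aromatises, so no stereocontrol is attempted. The precursor 16 and product 18 differ only by water (C45H46O6 to C45H44O5). The chroman half is begun from 6, which already carries the two-carbon side chain, so no aryl methyl ether has to be cleaved anywhere.

Step 1
Reactants: 1 3,5-bis(benzyloxy)phenol; 2 1-bromo-3-methylbut-2-ene
Product: 3 1,3-bis(benzyloxy)-5-[(3-methylbut-2-en-1-yl)oxy]benzene
Conditions: K2CO3, acetone, reflux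
Reagents that add atoms: none
Why: Williamson ether synthesis; carbonate in acetone favours O- over C-alkylation of the phenoxide, and the primary allylic bromide reacts at its unsubstituted carbon.

Step 2
Reactants: 3 1,3-bis(benzyloxy)-5-[(3-methylbut-2-en-1-yl)oxy]benzene
Product: 5 3,5-bis(benzyloxy)-2-(2-methylbut-3-en-2-yl)phenol, via ortho-dienone 4 (not isolated)
Conditions: PhNEt2, 190 °C, sealed tube, Ar, short reaction time
Reagents that add atoms: none
Why: Aromatic Claisen rearrangement; the [3,3] shift carries the tertiary allyl terminus to an ortho carbon (both are equivalent), and the amine solvent speeds tautomerisation of dienone 4 to the phenol before a second shift can occur.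

Step 3
Reactants: 6 methyl 2-(3,5-dihydroxyphenyl)acetate
Product: 7 methyl 2-[3,5-bis(benzyloxy)phenyl]acetate
Conditions: BnBr (2.2 equiv), K2CO3, acetone, reflux
Reagents that add atoms: benzyl bromide, BrCc1ccccc1
Why: Double Williamson etherification; carbonate is too weak to deprotonate the ester α-position, so only the phenols react.

Step 4
Reactants: 7 methyl 2-[3,5-bis(benzyloxy)phenyl]acetate
Product: 8 methyl 2-[3,5-bis(benzyloxy)-2-iodophenyl]acetate
Conditions: NIS (1.05 equiv), CF3CO2H (10 mol %), MeCN, 0 °C to rt, dark
Reagents that add atoms: N-iodosuccinimide, O=C1CCC(=O)N1I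
Why: Electrophilic aromatic iodination; the carbon ortho to the side chain is para to one ether and ortho to the other and is less hindered than the carbon between the two ethers, and one equivalent of reagent limits di-iodination.

Step 5
Reactants: 8 methyl 2-[3,5-bis(benzyloxy)-2-iodophenyl]acetate; 9 2-methylbut-3-yn-2-ol
Product: 10 methyl 2-[3,5-bis(benzyloxy)-2-(3-hydroxy-3-methylbut-1-yn-1-yl)phenyl]acetate
Conditions: PdCl2(PPh3)2 (3 mol %), CuI (5 mol %), Et3N, THF, 50 °C
Reagents that add atoms: none
Why: Sonogashira coupling; the aryl iodide adds oxidatively to zerovalent palladium despite two ortho substituents, and the tertiary propargylic alcohol needs no protection.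

Step 6
Reactants: 10 methyl 2-[3,5-bis(benzyloxy)-2-(3-hydroxy-3-methylbut-1-yn-1-yl)phenyl]acetate
Product: 12 methyl 2-(7-hydroxy-2,2-dimethylchroman-5-yl)acetate, via triol 11 (not isolated)
Conditions: H2 (1 atm), Pd/C, EtOAc, rt; filter, concentrate; then TsOH·H2O (10 mol %), PhMe, 70 °C
Reagents that add atoms: none
Why: Catalytic hydrogenation saturates the alkyne and hydrogenolyses both benzyl ethers; acid then ionises the tertiary alcohol of 11, and the only ortho phenol traps the cation in a six-membered dehydrative etherification, the other phenol being para to the chain and out of reach.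

Step 7
Reactants: 12 methyl 2-(7-hydroxy-2,2-dimethylchroman-5-yl)acetate
Product: 13 methyl 2-[7-(benzyloxy)-2,2-dimethylchroman-5-yl]acetate
Conditions: BnBr (1.1 equiv), K2CO3, acetone, reflux
Reagents that add atoms: benzyl bromide, BrCc1ccccc1
Why: Williamson etherification of the single remaining phenol; the ester and the ring D ether are inert to carbonate.

Step 8
Reactants: 13 methyl 2-[7-(benzyloxy)-2,2-dimethylchroman-5-yl]acetate
Product: 14 racemic methyl 2-[7-(benzyloxy)-2,2-dimethylchroman-5-yl]-2-bromoacetate
Conditions: LiN(SiMe3)2 (1.05 equiv), THF, −78 °C; then cannulated into NBS (1.1 equiv), THF, −78 °C; aq. NH4Cl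
Reagents that add atoms: N-bromosuccinimide, O=C1CCC(=O)N1Br
Why: Electrophilic bromination of an ester enolate; the enolate outcompetes ring C for the bromine source at −78 °C, no radical chain reaches the benzylic C4, and inverse addition limits dibromination.

Step 9
Reactants: 5 3,5-bis(benzyloxy)-2-(2-methylbut-3-en-2-yl)phenol; 14 racemic methyl 2-[7-(benzyloxy)-2,2-dimethylchroman-5-yl]-2-bromoacetate
Product: 15 racemic methyl 2-[7-(benzyloxy)-2,2-dimethylchroman-5-yl]-2-[3,5-bis(benzyloxy)-2-(2-methylbut-3-en-2-yl)phenoxy]acetate
Conditions: Cs2CO3, MeCN, rt to 40 °C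
Reagents that add atoms: none
Why: SN2 displacement of an activated α-bromo ester by a caesium phenoxide; the electrophile has no β-hydrogen, so elimination is impossible, and the loose ion pair in a polar aprotic solvent favours reaction at oxygen.

Step 10
Reactants: 15 racemic methyl 2-[7-(benzyloxy)-2,2-dimethylchroman-5-yl]-2-[3,5-bis(benzyloxy)-2-(2-methylbut-3-en-2-yl)phenoxy]acetate
Product: 16 racemic 2-[7-(benzyloxy)-2,2-dimethylchroman-5-yl]-2-[3,5-bis(benzyloxy)-2-(2-methylbut-3-en-2-yl)phenoxy]acetaldehyde
Conditions: i-Bu2AlH (1.1 equiv), PhMe/CH2Cl2, −78 °C; MeOH at −78 °C, then aq. KNaC4H4O6; crude product used directly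
Reagents that add atoms: none
Why: Partial reduction of an ester with i-Bu2AlH; the α-aryloxy oxygen chelates aluminium and holds the tetrahedral adduct until the cold quench, and the unactivated alkene is not hydroaluminated at this temperature.

Step 11
Reactants: 16 racemic 2-[7-(benzyloxy)-2,2-dimethylchroman-5-yl]-2-[3,5-bis(benzyloxy)-2-(2-methylbut-3-en-2-yl)phenoxy]acetaldehyde
Product: 18 4,6-bis(benzyloxy)-2-[7-(benzyloxy)-2,2-dimethylchroman-5-yl]-7-(2-methylbut-3-en-2-yl)benzofuran, via dihydrobenzofuran-3-ol 17 (not isolated)
Conditions: BF3·OEt2 (30 mol %), 4 Å molecular sieves, CH2Cl2 (0.01 M), −40 to 0 °C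
Reagents that add atoms: none
Why: BF3 binds the aldehyde oxygen of 16, and the ring A carbon ortho to the ether oxygen (future C3a) attacks the carbonyl carbon (future C3) in an intramolecular Friedel–Crafts hydroxyalkylation that gives boron-bound 17. Ionisation of the C3–O bond of 17, helped by the three ring A oxygens, and loss of the C2 proton expel water and aromatise ring B; the closure is 5-exo-trig at the carbonyl, the ring atoms being O1, C2, C3, C3a and C7a. The closest known reaction type is the acid-promoted cyclodehydration of α-aryloxy aldehydes, acetals and ketones to benzofurans. No stereocentre is formed: the one in 16 becomes sp2 and both diastereomers of 17 converge on 18. For site selectivity, one of the two carbons ortho to the ether oxygen bears hydrogen and the other the quaternary allyl carbon, so substitution can occur at one place only; ipso attack at the blocked carbon would have to expel a tert-allyl cation and is held back by sterics, low temperature and an aprotic Lewis acid. The aryl group ends at C2 and not C3 because the carbonyl is an aldehyde on the carbon next to the aryl-bearing carbon. For chemoselectivity, ring C could reach the aldehyde only through a four-membered ring and the vinyl group only through an eight-membered ring, high dilution suppresses intermolecular hydroxyalkylation, and the benzyl ethers and ring D are inert to BF3·OEt2 at 0 °C. The sieves take up the water, so no strong protic acid builds up to hydrate or shift the terminal alkene.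

Step 12
Reactants: 18 4,6-bis(benzyloxy)-2-[7-(benzyloxy)-2,2-dimethylchroman-5-yl]-7-(2-methylbut-3-en-2-yl)benzofuran
Product: 19 2-(7-hydroxy-2,2-dimethylchroman-5-yl)-7-(2-methylbut-3-en-2-yl)benzofuran-4,6-diol
Conditions: BCl3 (6 equiv), C6HMe5 (10 equiv), CH2Cl2, −78 °C; MeOH at −78 °C, then aq. NaHCO3
Reagents that add atoms: none
Why: Lewis-acid cleavage of aryl benzyl ethers with a cation scavenger; pentamethylbenzene takes up each benzyl cation by Friedel–Crafts alkylation before it can attack C3 or C5, and the low temperature with a cold buffered quench spares the vinyl group and the tertiary ether of ring D, whereas hydrogenolysis would reduce the alkene.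

Compound list

1 | 3,5-bis(benzyloxy)phenol | Oc1cc(OCc2ccccc2)cc(OCc2ccccc2)c1 | starting material
2 | 1-bromo-3-methylbut-2-ene | CC(C)=CCBr | starting material
3 | 1,3-bis(benzyloxy)-5-[(3-methylbut-2-en-1-yl)oxy]benzene | CC(C)=CCOc1cc(OCc2ccccc2)cc(OCc2ccccc2)c1 | intermediate
4 | racemic 3,5-bis(benzyloxy)-6-(2-methylbut-3-en-2-yl)cyclohexa-2,4-dien-1-one | C=CC(C)(C)C1C(=O)C=C(OCc2ccccc2)C=C1OCc1ccccc1 | intermediate (not isolated)
5 | 3,5-bis(benzyloxy)-2-(2-methylbut-3-en-2-yl)phenol | C=CC(C)(C)c1c(O)cc(OCc2ccccc2)cc1OCc1ccccc1 | intermediate
6 | methyl 2-(3,5-dihydroxyphenyl)acetate | COC(=O)Cc1cc(O)cc(O)c1 | starting material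
7 | methyl 2-[3,5-bis(benzyloxy)phenyl]acetate | COC(=O)Cc1cc(OCc2ccccc2)cc(OCc2ccccc2)c1 | intermediate
8 | methyl 2-[3,5-bis(benzyloxy)-2-iodophenyl]acetate | COC(=O)Cc1cc(OCc2ccccc2)cc(OCc2ccccc2)c1I | intermediate
9 | 2-methylbut-3-yn-2-ol | C#CC(C)(C)O | starting material
10 | methyl 2-[3,5-bis(benzyloxy)-2-(3-hydroxy-3-methylbut-1-yn-1-yl)phenyl]acetate | COC(=O)Cc1cc(OCc2ccccc2)cc(OCc2ccccc2)c1C#CC(C)(C)O | intermediate
11 | methyl 2-[3,5-dihydroxy-2-(3-hydroxy-3-methylbutyl)phenyl]acetate | COC(=O)Cc1cc(O)cc(O)c1CCC(C)(C)O | intermediate (not isolated)
12 | methyl 2-(7-hydroxy-2,2-dimethylchroman-5-yl)acetate | COC(=O)Cc1cc(O)cc2c1CCC(C)(C)O2 | intermediate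
13 | methyl 2-[7-(benzyloxy)-2,2-dimethylchroman-5-yl]acetate | COC(=O)Cc1cc(OCc2ccccc2)cc2c1CCC(C)(C)O2 | intermediate
14 | racemic methyl 2-[7-(benzyloxy)-2,2-dimethylchroman-5-yl]-2-bromoacetate | COC(=O)C(Br)c1cc(OCc2ccccc2)cc2c1CCC(C)(C)O2 | intermediate
15 | racemic methyl 2-[7-(benzyloxy)-2,2-dimethylchroman-5-yl]-2-[3,5-bis(benzyloxy)-2-(2-methylbut-3-en-2-yl)phenoxy]acetate | C=CC(C)(C)c1c(OCc2ccccc2)cc(OCc2ccccc2)cc1OC(C(=O)OC)c1cc(OCc2ccccc2)cc2c1CCC(C)(C)O2 | intermediate
16 | racemic 2-[7-(benzyloxy)-2,2-dimethylchroman-5-yl]-2-[3,5-bis(benzyloxy)-2-(2-methylbut-3-en-2-yl)phenoxy]acetaldehyde | C=CC(C)(C)c1c(OCc2ccccc2)cc(OCc2ccccc2)cc1OC(C=O)c1cc(OCc2ccccc2)cc2c1CCC(C)(C)O2 | intermediate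
17 | 4,6-bis(benzyloxy)-2-[7-(benzyloxy)-2,2-dimethylchroman-5-yl]-7-(2-methylbut-3-en-2-yl)-2,3-dihydrobenzofuran-3-ol, racemic mixture of diastereomers, boron-bound in the flask | C=CC(C)(C)c1c(OCc2ccccc2)cc(OCc2ccccc2)c2c1OC(c1cc(OCc3ccccc3)cc3c1CCC(C)(C)O3)C2O | intermediate (not isolated)
18 | 4,6-bis(benzyloxy)-2-[7-(benzyloxy)-2,2-dimethylchroman-5-yl]-7-(2-methylbut-3-en-2-yl)benzofuran | C=CC(C)(C)c1c(OCc2ccccc2)cc(OCc2ccccc2)c2cc(-c3cc(OCc4ccccc4)cc4c3CCC(C)(C)O4)oc12 | intermediate
19 | 2-(7-hydroxy-2,2-dimethylchroman-5-yl)-7-(2-methylbut-3-en-2-yl)benzofuran-4,6-diol | C=CC(C)(C)c1c(O)cc(O)c2cc(-c3cc(O)cc4c3CCC(C)(C)O4)oc12 | target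

Total step count: 12 (two to phenol 5, six to bromo ester 14, four from the union to the target). Longest linear sequence: 10 steps (6 to 19, steps 3–12).

Least certain steps

Step 11 (key step). The aldehyde may be consumed by intermolecular hydroxyalkylation of the very nucleophilic ring A, by ipso attack at the blocked ortho carbon with loss of the tert-allyl cation, or by enolisation and decomposition before ring closure. The fallback forms the same C3–C3a bond by acylation. It sets out from 15 and returns at 18. Saponification of 15 (LiOH, THF/H2O, rt) should give racemic 2-[7-(benzyloxy)-2,2-dimethylchroman-5-yl]-2-[3,5-bis(benzyloxy)-2-(2-methylbut-3-en-2-yl)phenoxy]acetic acid F1. Its mixed anhydride with trifluoroacetic anhydride (CH2Cl2, 0 °C) should acylate the same free ortho carbon to give racemic 4,6-bis(benzyloxy)-2-[7-(benzyloxy)-2,2-dimethylchroman-5-yl]-7-(2-methylbut-3-en-2-yl)benzofuran-3(2H)-one F2. NaBH4 (MeOH/THF, 0 °C) would reduce F2 to 17, and a trace of TsOH in CH2Cl2 would dehydrate 17 to 18.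

Step 2. The dienone may undergo a further Cope shift to the para carbon, and the product phenol may go on to the abnormal Claisen product or close onto its own vinyl group on prolonged heating. The fallback interrupts the sequence by acylation; it sets out from 3 and returns at 5. Heating 3 in PhNEt2 with Ac2O and NaOAc (180 °C, sealed) should trap the first-formed phenol as 3,5-bis(benzyloxy)-2-(2-methylbut-3-en-2-yl)phenyl acetate F3, which lacks the free hydroxyl needed for the follow-up reactions. Methanolysis (K2CO3, MeOH, rt) would then release 5.

Step 9 (with step 8 before it). Substitution between two ortho-hindered partners may be slow, the phenoxide may alkylate at carbon, and the enolate bromination may over-brominate. The fallback replaces SN2 by carbene O–H insertion; it sets out from 13 and 5 and returns at 15, bypassing 14. Diazo transfer to 13 (4-acetamidobenzenesulfonyl azide, DBU, MeCN, rt) should give methyl 2-[7-(benzyloxy)-2,2-dimethylchroman-5-yl]-2-diazoacetate F4. Slow addition of F4 to 5 and Rh2(OAc)4 (1 mol %) in CH2Cl2 at rt should insert the carbene into the phenolic O–H bond, which is much faster than cyclopropanation of a hindered monosubstituted alkene.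

Step 10. Reduction may run on to the primary alcohol, or the enolisable aldehyde may degrade during work-up. The fallback separates reduction from oxidation; it sets out from 15 and returns at 16. LiAlH4 (THF, 0 °C) should give racemic 2-[7-(benzyloxy)-2,2-dimethylchroman-5-yl]-2-[3,5-bis(benzyloxy)-2-(2-methylbut-3-en-2-yl)phenoxy]ethan-1-ol F5, and Dess–Martin periodinane (NaHCO3, CH2Cl2, 0 °C) should oxidise F5 to 16 under buffered, non-enolising conditions.

Step 12. Acid set free on quenching may add the C6 hydroxyl across the vinyl group, the Lewis acid may ionise the tertiary C–O bond of ring D, or benzyl cations that escape the scavenger may alkylate C3 or C5. The fallback changes the mechanism from electrophilic to nucleophilic dealkylation; it sets out from 18 and returns at 19 with no new intermediate. NaSEt in degassed DMF at 120 °C should remove each benzyl group by SN2 attack at the benzylic carbon, leaving the alkene, ring D and the benzofuran in a basic, acid-free medium; acidification at 0 °C would then give 19.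

Further compounds

F1 | step 11 | racemic 2-[7-(benzyloxy)-2,2-dimethylchroman-5-yl]-2-[3,5-bis(benzyloxy)-2-(2-methylbut-3-en-2-yl)phenoxy]acetic acid | C=CC(C)(C)c1c(OCc2ccccc2)cc(OCc2ccccc2)cc1OC(C(=O)O)c1cc(OCc2ccccc2)cc2c1CCC(C)(C)O2
F2 | step 11 | racemic 4,6-bis(benzyloxy)-2-[7-(benzyloxy)-2,2-dimethylchroman-5-yl]-7-(2-methylbut-3-en-2-yl)benzofuran-3(2H)-one | C=CC(C)(C)c1c(OCc2ccccc2)cc(OCc2ccccc2)c2c1OC(c1cc(OCc3ccccc3)cc3c1CCC(C)(C)O3)C2=O
F3 | step 2 | 3,5-bis(benzyloxy)-2-(2-methylbut-3-en-2-yl)phenyl acetate | C=CC(C)(C)c1c(OC(C)=O)cc(OCc2ccccc2)cc1OCc1ccccc1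
F4 | step 9 | methyl 2-[7-(benzyloxy)-2,2-dimethylchroman-5-yl]-2-diazoacetate | COC(=O)C(=[N+]=[N-])c1cc(OCc2ccccc2)cc2c1CCC(C)(C)O2
F5 | step 10 | racemic 2-[7-(benzyloxy)-2,2-dimethylchroman-5-yl]-2-[3,5-bis(benzyloxy)-2-(2-methylbut-3-en-2-yl)phenoxy]ethan-1-ol | C=CC(C)(C)c1c(OCc2ccccc2)cc(OCc2ccccc2)cc1OC(CO)c1cc(OCc2ccccc2)cc2c1CCC(C)(C)O2
F0 | step 12 | none | none
A1 | alternative 1 | (E)-3-{[4,6-bis(benzyloxy)-7-(2-methylbut-3-en-2-yl)benzofuran-2-yl]methylidene}-6,6-dimethyltetrahydro-2H-pyran-2-one | O=C1OC(C)(C)CC/C1=C\c1cc2c(OCc3ccccc3)cc(OCc3ccccc3)c(C(C)(C)C=C)c2o1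
A2 | alternative 1 | tert-butyl acetoacetate | CC(=O)CC(=O)OC(C)(C)C
A3 | alternative 1 | racemic all-trans tert-butyl 6-[4,6-bis(benzyloxy)-7-(2-methylbut-3-en-2-yl)benzofuran-2-yl]-5-(3-hydroxy-3-methylbutyl)-2,4-dioxocyclohexane-1-carboxylate (one enantiomer drawn) | O=C1CC(=O)[C@@H](CCC(C)(C)O)[C@H](c2cc3c(OCc4ccccc4)cc(OCc4ccccc4)c(C(C)(C)C=C)c3o2)[C@H]1C(=O)OC(C)(C)C
A4 | alternative 2 | 2-[5-(ethynyloxy)-5-methylhex-1-yn-1-yl]-4,6-bis(methoxymethoxy)-7-(2-methylbut-3-en-2-yl)benzofuran | C#COC(C)(C)CCC#Cc1cc2c(OCOC)cc(OCOC)c(C(C)(C)C=C)c2o1
A5 | alternative 2 | 2-ethynyl-4,4,5,5-tetramethyl-1,3,2-dioxaborolane | C#CB1OC(C)(C)C(C)(C)O1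
A6 | alternative 2 | chloro(cycloocta-1,5-diene)(pentamethylcyclopentadienyl)ruthenium, Cp*RuCl(cod) | [Ru+2].[Cl-].C[c-]1c(C)c(C)c(C)c1C.C1=CCCC=CCC1
A7 | alternative 2 | 2-{5-[4,6-bis(methoxymethoxy)-7-(2-methylbut-3-en-2-yl)benzofuran-2-yl]-2,2-dimethylchroman-7-yl}-4,4,5,5-tetramethyl-1,3,2-dioxaborolane | C=CC(C)(C)c1c(OCOC)cc(OCOC)c2cc(-c3cc(B5OC(C)(C)C(C)(C)O5)cc4c3CCC(C)(C)O4)oc12
A8 | alternative 3 | 1-[4,6-bis(benzyloxy)-7-(2-methylbut-3-en-2-yl)benzofuran-2-yl]-9-methyldec-8-ene-1,3,5-trione | CC(C)=CCCC(=O)CC(=O)CC(=O)c1cc2c(OCc3ccccc3)cc(OCc3ccccc3)c(C(C)(C)C=C)c2o1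
A9 | alternative 3 | 5-[4,6-bis(benzyloxy)-7-(2-methylbut-3-en-2-yl)benzofuran-2-yl]-4-(3-methylbut-2-enyl)benzene-1,3-diol | C=CC(C)(C)c1c(OCc2ccccc2)cc(OCc2ccccc2)c2cc(-c3cc(O)cc(O)c3CC=C(C)C)oc12
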